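One mole of initiator is the unit of this ledger: chains are counted in it.

| flask | free monomer | initiator | remark | time |
|---|---|---|---|---|
| gamma | 0.19 M (fed, over 1.5 min) | 0.5 mol% | run made earlier; the fed solution adds 0.10 times the starting volume |  |
| alpha | 0.29 M (fed, over 1.5 min) | 0.5 mol% | run made earlier; the fed solution adds 0.10 times the starting volume |  |
| flask | 0.38 M (fed, over 1.5 min) | 0.5 mol% | the fed solution adds 0.10 times the starting volume | 30 min |

| run | time / min | monomer in chains / % | free monomer / % |
|---|---|---|---|
| gamma | 4.00 | 0.9 | 97.8 |
| gamma | 10.0 | 5.3 | 94.7 |
| gamma | 20.0 | 13.1 | 85.4 |
| gamma | 30.0 | 22.3 | 77.0 |
| alpha | 2.50 | 1.3 | 99.3 |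
| alpha | 6.00 | 5.0 | 94.9 |
| alpha | 12.0 | 15.4 | 85.1 |
| alpha | 30.0 | 39.2 | 60.9 |

(scatter of a reading: 0.5 percentage points)

- charges are per starting volume, the dose included; the dosed solution carries all of it
- the average divides the monomer in chains by the number of chains begun, living and dead together
- the earlier runs were read with a standard deviation of 0.5 percentage points
- candidate steps: free monomer + living end -> monomer in chains + living end; monomer in chains + living end -> free monomer + living end; free monomer + initiator -> living end + monomer in chains
- the earlier runs do not show the number of chains; that part of a forecast is a guess

- average number of monomer units in a chain (chains begun, living or dead) at 30 min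
- part of the free monomer that has reacted at 30 min

1. Opening entry: the flask is charged with c(initiator) = 0.00190 M per starting volume. Every chain begun draws on this charge.

2. The fork: among the candidate steps, a mole of initiator has one way out. With free monomer it gives one living end and one monomer in chains, so each mole spent begins one chain.

3. Later entries: growth and its reverse shift monomer between free and chained, and the living end comes out of each step unchanged. Neither step changes the count of chains.

4. The alpha run takes up 1.3 % in its first 2.50 min, then 10 percentage points between 6.00 min and 12.0 min. Ends are still opening early on. That the books close well before 30 min is a guess, since the runs do not show chains.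

5. Closing: with the books closed, the average is the reacted part times the charge ratio, free monomer charged per mole of initiator charged, 200.

6. A straight line against charge through the readings of gamma and alpha at 30.0 min is a cheap estimate: it gives 54.4 % reacted in the flask, hence an average of 109.

The forecast differs, with 50 % reacted, less than this line gives, and an average of 102: “with initiation complete, dp ≈ 0.50/0.005 ≈ 100, slightly more if some initiator remains”.

The flask reaches 51.1 % reacted and an average of 102, with initiator down to 0.086 % of its charge.

    free monomer + living end → monomer in chains + living end, rate k1*[living end]*[free monomer] (k = 0.370 L mol⁻¹ s⁻¹)
    monomer in chains + living end → free monomer + living end, rate k2*[living end] as long as [monomer in chains] is above zero (k = 0.0250 s⁻¹)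
    free monomer + initiator → living end + monomer in chains (k = 0.0160 L mol⁻¹ s⁻¹)

The charge ratio turns that reacted part into 102. Among the simulated changes, the length of the run has the largest single effect on the average: the same flask left ten times as long stands at 161, against 102. There 80.4 % has reacted, and the charge ratio turns that into 161. The neighbouring flask with 0.2 mol% of initiator has a charge ratio of 500 and reacts 26.8 %, so the ledger gives 134, and that flask reads 134.

(The data are calculated for substances that don't exist, noise included.)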